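Retrosynthetic overview
1. The target is the atromentin core, a central 1,4-benzoquinone ring carrying two 4-hydroxyphenyl rings. Its two quinone enol oxygens bear the same (2Z,4S,5S)-4,5-epoxyhex-2-enoyl group. The last disconnection is at these two enol-ester C–O bonds, with the phenols masked as TBS ethers.
2. The strategy rests on this feature: in each side chain the Z C2=C3 alkene folds the chain so that a C1 carboxyl oxygen sits beside C5 of the trans-oxirane (O, C4, C5). The oxirane oxygen can therefore be traced back to a carboxyl oxygen through the six-membered lactone O1–C2–C3=C4–C5–C6.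
3. The oxirane comes from a trans-5-iodo-6-methyl-5,6-dihydropyran-2-one: hydroxide opens the lactone and the alkoxide displaces iodide with inversion. The lactone comes from achiral (2Z,4E)-hexa-2,4-dienoic acid by catalytic enantioselective 6-endo iodolactonization, and the acid from crotonaldehyde and a Still–Gennari phosphonate.
4. The core is made from bromanil through 2,5-dibromo-3,6-dimethoxyquinone, a double Suzuki–Miyaura coupling, global demethylation to atromentin and selective phenol silylation.
5. Ring order: the three carbocycles are bought. The δ-lactone ring closes first (step 3) and is exchanged for the oxirane ring (step 4). No ring is formed after that.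

Key step: step 3

Assumption: the sense of induction cannot be predicted safely for this substrate. Of the pseudoenantiomeric hydroquinine- and hydroquinidine-derived squaramides, the one that gives (5R,6S)-5 is meant.

Step 1
Reactants: 1 (E)-but-2-enal (crotonaldehyde); 2 methyl bis(2,2,2-trifluoroethyl)phosphonoacetate
Product: 3 methyl (2Z,4E)-hexa-2,4-dienoate
Conditions: KN(SiMe3)2, 18-crown-6, THF, −78 °C; aq. NH4Cl; careful concentration (volatile ester)
Reagents that add atoms: none
Why: In this Still–Gennari olefination the electron-poor trifluoroethyl phosphonate collapses fast from the kinetic adduct, so the new C2=C3 alkene should be Z, and the E alkene of 1 is carried over unchanged.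

Step 2
Reactants: 3 methyl (2Z,4E)-hexa-2,4-dienoate
Product: 4 (2Z,4E)-hexa-2,4-dienoic acid
Conditions: LiOH·H2O, THF/H2O, 0 °C → rt; 1 M HCl to pH 2–3, 0 °C
Reagents that add atoms: lithium hydroxide, [Li+].[OH-]
Why: This is an ester saponification by acyl–oxygen cleavage, and the carboxylate formed is not an acceptor for conjugate addition, so both alkene geometries should be kept.

Step 3
Reactants: 4 (2Z,4E)-hexa-2,4-dienoic acid
Product: 5 (5R,6S)-5-iodo-6-methyl-5,6-dihydro-2H-pyran-2-one (I and CH3 trans)
Conditions: NIS (1.2 equiv), N-[3,5-bis(trifluoromethyl)phenyl]squaramide of 9-amino-9-deoxy-epi-hydroquinine or 9-amino-9-deoxy-epi-hydroquinidine (10 mol %, pseudoenantiomer selected for (5R,6S)-5; the dihydro compound is chosen because it has no vinyl group for NIS to attack), 4 Å MS, toluene/CH2Cl2, −60 → −40 °C, dark; cold water wash, short cold silica pad, used at once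
Reagents that add atoms: N-iodosuccinimide, O=C1CCC(=O)N1I
Why: Proposed new method: the quinuclidine nitrogen of the catalyst deprotonates 4 to a tight ammonium carboxylate pair while the two squaramide N–H bonds bind and polarise NIS, so iodine is handed to one face of the C4=C5 alkene and the carboxylate oxygen, which the Z C2=C3 alkene keeps next to C5, attacks C5 from the opposite face. The closest known reaction types are the catalytic enantioselective 6-endo bromo- and iodolactonizations of 5-arylpent-4-enoic acids with bifunctional amine/hydrogen-bond-donor catalysts and the racemic iodolactonization of (Z)-2-en-4-ynoic and (2Z)-dienoic acids; a conjugated, alkyl-terminated dienoic acid under catalyst control has not been shown. The single new ring, the δ-lactone O1–C2–C3=C4–C5–C6, closes in the 6-endo mode, and both former alkene carbons end up in the ring. The relative configuration (I at C5 and CH3 at C6 trans) follows from stereospecific anti addition to the 4E alkene, and the absolute configuration (5R,6S) from the alkene face that the catalyst selects. The step needs site selectivity for C4=C5 over C2=C3, which the carboxyl group secures by making C2=C3 electron-poor, regioselectivity for oxygen attack at C5, which is favoured because the methyl-bearing carbon carries the positive charge of the iodonium ion better than C4 next to the acceptor-substituted vinyl group, and a slow uncatalysed reaction, which the poor nucleophilicity of the neutral acid and of the electron-poor diene at low temperature should provide. A leak into 5-exo closure at C4 would use the same iodonium face and would be funnelled by step 4 into the same oxirane enantiomer.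

Step 4
Reactants: 5 (5R,6S)-5-iodo-6-methyl-5,6-dihydro-2H-pyran-2-one
Product: 7 sodium (2Z,4S,5S)-4,5-epoxyhex-2-enoate, via iodohydrin carboxylate 6 (not isolated)
Conditions: NaOH (2.0 equiv, 0.5 M aq., slow addition), THF, 0 °C, dark; Et2O wash; freeze-drying; trituration with dry acetone (removes NaI)
Reagents that add atoms: sodium hydroxide, [Na+].[OH-]
Why: In this iodolactone-to-epoxide conversion, acyl–oxygen hydrolysis keeps the C5–O bond and its S configuration, the freed C5 alkoxide displaces the allylic iodide at C4 from the rear (intramolecular SN2, R becomes S) to give the trans-oxirane, and anti elimination of HI is disfavoured because H-6 and iodine are cis on the lactone ring.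

Step 5
Reactants: 8 tetrabromo-1,4-benzoquinone (bromanil)
Product: 9 2,5-dibromo-3,6-dimethoxy-1,4-benzoquinone
Conditions: NaOMe (2.1 equiv), MeOH, 0 °C → rt
Reagents that add atoms: sodium methoxide, C[O-].[Na+]
Why: This is a twofold addition–elimination on a haloquinone, and the first methoxy group, acting as a vinylogous ester donor, switches off C3 and C6, so the second methoxide should enter at C5.

Step 6
Reactants: 9 2,5-dibromo-3,6-dimethoxy-1,4-benzoquinone; 10 4-methoxyphenylboronic acid (2.5 equiv)
Product: 11 2,5-dimethoxy-3,6-bis(4-methoxyphenyl)-1,4-benzoquinone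
Conditions: PdCl2(dppf) (5 mol %), K3PO4, 1,4-dioxane/H2O (10:1), 80 °C
Reagents that add atoms: none
Why: In this double Suzuki–Miyaura coupling of a bromoquinone, zerovalent palladium inserts readily into the two symmetry-equivalent vinylogous acyl C–Br bonds, and the methyl-capped boronic acid supplies no phenoxide that could add to the quinone.

Step 7
Reactants: 11 2,5-dimethoxy-3,6-bis(4-methoxyphenyl)-1,4-benzoquinone
Product: 12 atromentin, 2,5-dihydroxy-3,6-bis(4-hydroxyphenyl)-1,4-benzoquinone
Conditions: BBr3 (8 equiv), CH2Cl2, −78 °C → rt; then H2O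
Reagents that add atoms: none
Why: In this Lewis-acid ether cleavage, BBr3 complexes each methoxy oxygen and bromide removes the methyl group by SN2, so the two aryl ethers and the two vinylogous esters should fall in one operation.

Step 8
Reactants: 12 atromentin
Product: 14 2,5-dihydroxy-3,6-bis[4-(tert-butyldimethylsilyloxy)phenyl]-1,4-benzoquinone, via tetrakis-TBS ether 13 (not isolated)
Conditions: TBSCl (5 equiv), imidazole, DMF, rt; then AcOH/THF/H2O (3:1:1), rt
Reagents that add atoms: tert-butyldimethylsilyl chloride, CC(C)(C)[Si](C)(C)Cl
Why: Exhaustive silylation is followed by selective hydrolysis, because the two quinone O–Si bonds are vinylogous silyl esters that aqueous acetic acid cleaves, whereas aryl TBS ethers persist under these conditions.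

Step 9
Reactants: 7 sodium (2Z,4S,5S)-4,5-epoxyhex-2-enoate (2.5 equiv); 14 2,5-dihydroxy-3,6-bis[4-(tert-butyldimethylsilyloxy)phenyl]-1,4-benzoquinone
Product: 16 2,5-bis[4-(tert-butyldimethylsilyloxy)phenyl]-3,6-dioxocyclohexa-1,4-diene-1,4-diyl bis[(2Z,4S,5S)-4,5-epoxyhex-2-enoate], via mixed anhydride 15 (not isolated)
Conditions: 7, 2,4,6-Cl3C6H2COCl (2.4 equiv), 15-crown-5 (cat.), THF, 0 °C; then 14, Et3N (2.2 equiv), DMAP (0.2 equiv), toluene, −10 → 0 °C
Reagents that add atoms: 2,4,6-trichlorobenzoyl chloride, O=C(Cl)c1c(Cl)cc(Cl)cc1Cl (its atoms are held only in intermediate 15)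
Why: This Yamaguchi esterification starts from the carboxylate salt, so the free Z-epoxy acid that could lactonise onto its own oxirane never arises; the shielded trichlorobenzoyl carbonyl directs DMAP and the quinone enolate to the enoyl carbonyl, only the two acidic quinone hydroxyls are free, and C4 and C5 are not touched.

Step 10
Reactants: 16 bis-TBS ether of the target
Product: 17 target, 2,5-bis(4-hydroxyphenyl)-3,6-dioxocyclohexa-1,4-diene-1,4-diyl bis[(2Z,4S,5S)-4,5-epoxyhex-2-enoate]
Conditions: Et3N·3HF, THF, 0 °C → rt; pH 5–6 buffer work-up
Reagents that add atoms: none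
Why: This fluoride-driven cleavage of aryl silyl ethers runs under weakly acidic conditions, so the phenols appear as neutral O–H groups rather than phenoxides that could attack the enol esters, and the oxiranes, whose allylic position is deactivated by the acceptor-substituted alkene, should not be opened at this temperature.

Compound list
1 | (E)-but-2-enal | C/C=C/C=O | starting material
2 | methyl bis(2,2,2-trifluoroethyl)phosphonoacetate | COC(=O)CP(=O)(OCC(F)(F)F)OCC(F)(F)F | starting material
3 | methyl (2Z,4E)-hexa-2,4-dienoate | C/C=C/C=C\C(=O)OC | intermediate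
4 | (2Z,4E)-hexa-2,4-dienoic acid | C/C=C/C=C\C(=O)O | intermediate
5 | (5R,6S)-5-iodo-6-methyl-5,6-dihydro-2H-pyran-2-one | C[C@@H]1OC(=O)C=C[C@H]1I | intermediate
6 | sodium (2Z,4R,5S)-5-hydroxy-4-iodohex-2-enoate | C[C@H](O)[C@@H](/C=C\C(=O)[O-])I.[Na+] | intermediate
7 | sodium (2Z,4S,5S)-4,5-epoxyhex-2-enoate | C[C@@H]1O[C@H]1/C=C\C(=O)[O-].[Na+] | intermediate
8 | tetrabromo-1,4-benzoquinone | O=C1C(Br)=C(Br)C(=O)C(Br)=C1Br | starting material
9 | 2,5-dibromo-3,6-dimethoxy-1,4-benzoquinone | COC1=C(Br)C(=O)C(OC)=C(Br)C1=O | intermediate
10 | 4-methoxyphenylboronic acid | COc1ccc(B(O)O)cc1 | starting material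
11 | 2,5-dimethoxy-3,6-bis(4-methoxyphenyl)-1,4-benzoquinone | COC1=C(c2ccc(OC)cc2)C(=O)C(OC)=C(c2ccc(OC)cc2)C1=O | intermediate
12 | atromentin | OC1=C(c2ccc(O)cc2)C(=O)C(O)=C(c2ccc(O)cc2)C1=O | intermediate
13 | 2,5-bis(tert-butyldimethylsilyloxy)-3,6-bis[4-(tert-butyldimethylsilyloxy)phenyl]-1,4-benzoquinone | CC(C)(C)[Si](C)(C)OC1=C(c2ccc(O[Si](C)(C)C(C)(C)C)cc2)C(=O)C(O[Si](C)(C)C(C)(C)C)=C(c2ccc(O[Si](C)(C)C(C)(C)C)cc2)C1=O | intermediate
14 | 2,5-dihydroxy-3,6-bis[4-(tert-butyldimethylsilyloxy)phenyl]-1,4-benzoquinone | OC1=C(c2ccc(O[Si](C)(C)C(C)(C)C)cc2)C(=O)C(O)=C(c2ccc(O[Si](C)(C)C(C)(C)C)cc2)C1=O | intermediate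
15 | (2Z,4S,5S)-4,5-epoxyhex-2-enoic 2,4,6-trichlorobenzoic anhydride | C[C@@H]1O[C@H]1/C=C\C(=O)OC(=O)c1c(Cl)cc(Cl)cc1Cl | intermediate
16 | bis-TBS ether of the target | C[C@@H]1O[C@H]1/C=C\C(=O)OC1=C(c2ccc(O[Si](C)(C)C(C)(C)C)cc2)C(=O)C(OC(=O)/C=C\[C@@H]2O[C@H]2C)=C(c2ccc(O[Si](C)(C)C(C)(C)C)cc2)C1=O | intermediate
17 | CNP0407724.1 | C[C@@H]1O[C@H]1/C=C\C(=O)OC1=C(c2ccc(O)cc2)C(=O)C(OC(=O)/C=C\[C@@H]2O[C@H]2C)=C(c2ccc(O)cc2)C1=O | target

Total step count: 10. Longest linear sequence: 6 steps (1, 2, 3, 4, 9, 10; the core branch 5, 6, 7, 8, 9, 10 is equally long).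

Steps most likely to fail

Step 3.
- What may go wrong:
  - Facial discrimination may be weak at an alkene whose ends differ only as methyl and vinyl.
  - Iodine transfer to the electron-poor diene may be slow, so that the uncatalysed pathway gains weight.
  - The 2Z alkene may isomerise before ring closure.
  - The allylic C–I centre may epimerise by iodide exchange.
- Consequence: two copies of 7 are attached in step 9, so any minor enantiomer is drained into a heterochiral diastereomer that would have to be separated.
- Fallback (known chemistry): it sets out from 1 and comes back at 7. Luche reduction of 1 (NaBH4, CeCl3·7H2O, MeOH) should give (E)-but-2-en-1-ol F1. Sharpless asymmetric epoxidation (Ti(OiPr)4, L-(+)-diisopropyl tartrate, tBuOOH, 4 Å MS, CH2Cl2, −20 °C) should give (2S,3S)-2,3-epoxybutan-1-ol F2. Parikh–Doering oxidation (SO3·pyridine, DMSO, Et3N) should give (2R,3S)-2,3-epoxybutanal F3, which is kept in solution. Still–Gennari olefination with 2 should give methyl (2Z,4S,5S)-4,5-epoxyhex-2-enoate F4. One equivalent of NaOH in THF/H2O at 0 °C then delivers 7.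

Step 4.
- What may go wrong:
  - Vinylogous deprotonation at the iodine-bearing carbon may be followed by eliminative ring opening.
  - HI may be lost towards the aromatic-like pyranone.
  - The neighbouring carboxylate, instead of the alkoxide, may displace iodide.
  - The oxirane may open hydrolytically during isolation of the salt.
- Fallback: it sets out from 5 and comes back at 7. The lactone is opened in a non-aqueous medium by the small stationary amount of methoxide that K2CO3 gives in MeOH at −20 °C. The product is the neutral, extractable and chromatographable methyl (2Z,4S,5S)-4,5-epoxyhex-2-enoate F5, which is freed from iodide and side products before any hydroxide is used. It is then saponified with one equivalent of NaOH (THF/H2O, 0 °C) to 7.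

Step 9.
- What may go wrong:
  - The Z enoate may isomerise to E through reversible conjugate addition of DMAP.
  - The second acylation of a hindered, weakly nucleophilic quinone enolate may stay incomplete.
  - The oxirane oxygen may take part at the activated acyl group.
  - Acyl groups may be lost from the vinylogous anhydride during purification.
- Fallback: it sets out from 14 and comes back at 16, with the roles of the partners reversed, so that the delicate acid is never activated. Treatment of 14 with (COCl)2 and catalytic DMF in CH2Cl2 should give 2,5-dichloro-3,6-bis[4-(tert-butyldimethylsilyloxy)phenyl]-1,4-benzoquinone F6. Salt 7 (2 equiv, 15-crown-5, MeCN, rt) then displaces both chlorides by addition–elimination to give 16.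

Further compounds
F1 | step 3 | (E)-but-2-en-1-ol | C/C=C/CO
F2 | step 3 | (2S,3S)-2,3-epoxybutan-1-ol | C[C@@H]1O[C@H]1CO
F3 | step 3 | (2R,3S)-2,3-epoxybutanal | C[C@@H]1O[C@H]1C=O
F4 | step 3 | methyl (2Z,4S,5S)-4,5-epoxyhex-2-enoate | C[C@@H]1O[C@H]1/C=C\C(=O)OC
F5 | step 4 | methyl (2Z,4S,5S)-4,5-epoxyhex-2-enoate (same compound as F4, here made from 5) | C[C@@H]1O[C@H]1/C=C\C(=O)OC
F6 | step 9 | 2,5-dichloro-3,6-bis[4-(tert-butyldimethylsilyloxy)phenyl]-1,4-benzoquinone | ClC1=C(c2ccc(O[Si](C)(C)C(C)(C)C)cc2)C(=O)C(Cl)=C(c2ccc(O[Si](C)(C)C(C)(C)C)cc2)C1=O
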